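**Retrosynthetic overview**
1. Endgame: the chlorohydrin comes from the 4α,18-epoxide (chloride at C18) and the butenolide from a 3-furyl carbinol (singlet oxygen). The acetates (C6, C19) and the (S)-2-methylbutanoates (C1, C12) are put on by late acylations; C12 is set by CBS reduction of the furyl ketone.
2. C1–OH and C10–H are set together by β-face hydroboration of the C1=C10 alkene that the key step leaves behind.
3. Key disconnection, C2–C3 and C4–C5: ring A by an intramolecular Diels–Alder reaction of a ring B vinylcyclohexene (C2=C1–C10=C5) with a pyruvate enol ether (C3=C4) held on a temporary diisopropylsilylene. The enabling feature is that the tertiary oxygen on C4 and the oxygen on C19 (the carbon on C5) lie 1,3-syn across the C4–C5 bond (both α) while C18 is anti to C19, so O19–Si–O4 is a strain-free six-membered bridge whose two oxygens stay in the target.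
4. Ring B is made first, from (R)-carvone: cuprate addition/enolate alkylation (C8, C9), ozonolytic dealkenylation, epoxidation/isomerisation to the 1,3-dione, 1,3-dioxin vinylogous ester (C19), vinyl addition with Stork–Danheiser transposition, Luche reduction (C6).
5. Order of ring formation: ring B (chiral pool) → ring A together with the silylene ring (key step) → spiro-epoxide → butenolide (from the furan).

Key step: step 12

Remark on numbering: clerodane numbering is used for every intermediate. Ring A = C1–C5 and C10; ring B = C5–C10; C11–C12 side chain; C13–C16 lactone; C17 = methyl on C8; C18 = carbon on C4; C19 = carbon on C5; C20 = methyl on C9. α is the face of C19 and C20.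
Remark on the target: read from the SMILES it is 1R,4R,5R,6S,8R,9S,10R,12S, that is a trans-decalin (10β-H) with 1β-O, 4α-OH, 18-Cl on the β carbon, 6α-OAc, and both 2-methylbutanoates (S).
Assumption: (R)-carvone, 2-(benzyloxy)ethanol, methyl pyruvate, 3-bromofuran and (S)-2-methylbutanoic acid are bought.

**Route**

Step 1
Reactants: 1 2-(benzyloxy)ethanol
Product: 2 2-(benzyloxy)ethyl trifluoromethanesulfonate
Conditions: Tf2O, pyridine, CH2Cl2, −78 → −20 °C; used at once
Reagents that add atoms: trifluoromethanesulfonic anhydride, O=S(=O)(OS(=O)(=O)C(F)(F)F)C(F)(F)F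
Why: O-sulfonylation of an unhindered primary alcohol should give the reactive alkyl triflate needed to alkylate a hindered enolate; no stereocenter is involved.

Step 2
Reactants: 3 (R)-carvone; 2 2-(benzyloxy)ethyl trifluoromethanesulfonate
Product: 5 (2S,3R,5R)-2-[2-(benzyloxy)ethyl]-2,3-dimethyl-5-(prop-1-en-2-yl)cyclohexan-1-one, via lithium enolate 4 (not isolated)
Conditions: Me2CuLi (from MeLi, CuI), Et2O, −78 → 0 °C; then 2, THF, −78 → 0 °C
Reagents that add atoms: lithium dimethylcuprate, [Li+].C[Cu-]C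
Why: Cuprate conjugate addition followed by enolate C-alkylation: methyl should add to C8 anti to the isopropenyl group and the triflate should then alkylate the C9 enolate anti to the new C8 methyl, so that C17 and C20 are cis and the quaternary C9 is set from the carvone stereocenter.

Step 3
Reactants: 5 (2S,3R,5R)-2-[2-(benzyloxy)ethyl]-2,3-dimethyl-5-(prop-1-en-2-yl)cyclohexan-1-one
Product: 7 (5R,6S)-6-[2-(benzyloxy)ethyl]-5,6-dimethylcyclohex-2-en-1-one, via methoxy hydroperoxide 6 (not isolated)
Conditions: O3, CH2Cl2/MeOH, −78 °C; then Cu(OAc)2·H2O, FeSO4·7H2O, −78 °C → rt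
Reagents that add atoms: none
Why: Criegee ozonolysis in methanol gives the α-methoxy hydroperoxide, which divalent iron reduces to an alkoxy radical that loses methyl acetate by β-scission; divalent copper oxidises the ring radical to the alkene, which should end in conjugation with the ketone (ozonolytic dealkenylation, net redox-neutral so both metal salts return to their starting oxidation states), and C8 and C9 are untouched.

Step 4
Reactants: 7 (5R,6S)-6-[2-(benzyloxy)ethyl]-5,6-dimethylcyclohex-2-en-1-one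
Product: 8 5,6-epoxy ketone (2,3-epoxide of 7, expected on the β face, trans to the C8 methyl)
Conditions: 30% H2O2, NaOH (cat.), MeOH, 0 °C
Reagents that add atoms: hydrogen peroxide, OO
Why: Weitz–Scheffer nucleophilic epoxidation of the enone, hydroperoxide adding to C6 anti to the C8 methyl; the epoxide configuration is erased in step 5, so either epimer serves.

Step 5
Reactants: 8 5,6-epoxy ketone
Product: 9 (4S,5R)-4-[2-(benzyloxy)ethyl]-4,5-dimethylcyclohexane-1,3-dione
Conditions: Pd(PPh3)4 (cat.), 1,2-bis(diphenylphosphino)ethane (cat.), toluene, 100 °C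
Reagents that add atoms: none
Why: Zerovalent-palladium-catalysed isomerisation of an α,β-epoxy ketone to a 1,3-diketone (oxidative addition into the Cα–O bond, β-hydride elimination at C6, tautomerisation), which places the C6 oxygen without touching C8 or C9.

Step 6
Reactants: 9 (4S,5R)-4-[2-(benzyloxy)ethyl]-4,5-dimethylcyclohexane-1,3-dione
Product: 10 (6S,7R)-6-[2-(benzyloxy)ethyl]-6,7-dimethyl-7,8-dihydro-4H-1,3-benzodioxin-5(6H)-one
Conditions: paraformaldehyde, BF3·OEt2, CH2Cl2, rt
Reagents that add atoms: formaldehyde (as paraformaldehyde), C=O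
Why: Lewis-acid-promoted hydroxymethylation of C5 and acetalisation with a second formaldehyde (a known way to 4H-1,3-dioxin vinylogous esters of cyclic 1,3-diones) should close the dioxin onto the less hindered C6 carbonyl, installing C19 and leaving the neopentyl C10 carbonyl as the vinylogous ester carbonyl.

Step 7
Reactants: 10 (6S,7R)-6-[2-(benzyloxy)ethyl]-6,7-dimethyl-7,8-dihydro-4H-1,3-benzodioxin-5(6H)-one
Product: 12 (4S,5R)-4-[2-(benzyloxy)ethyl]-3-ethenyl-2-(hydroxymethyl)-4,5-dimethylcyclohex-2-en-1-one, via tertiary alcohol 11 (not isolated)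
Conditions: CH2=CHMgBr, CeCl3, THF, −78 → 0 °C; then 1 M HCl, THF/H2O, rt
Reagents that add atoms: vinylmagnesium bromide, C=C[Mg]Br; water, O
Why: Organocerium 1,2-addition to the hindered vinylogous ester carbonyl followed by Stork–Danheiser transposition: acid ionises the tertiary allylic alcohol, water adds at C6, and the O–CH2–O link falls apart to formaldehyde and the free C19 hydroxyl, giving the C5=C10/vinyl diene with the C6 ketone.

Step 8
Reactants: 12 (4S,5R)-4-[2-(benzyloxy)ethyl]-3-ethenyl-2-(hydroxymethyl)-4,5-dimethylcyclohex-2-en-1-one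
Product: 13 (1S,4S,5R)-4-[2-(benzyloxy)ethyl]-3-ethenyl-2-(hydroxymethyl)-4,5-dimethylcyclohex-2-en-1-ol (6α-OH)
Conditions: NaBH4, CeCl3·7H2O, MeOH, −78 °C
Reagents that add atoms: none
Why: Luche 1,2-reduction; hydride should add to C6 from the β face (axial attack, or attack anti to an axial C8 methyl in the other ring conformer), giving the hydroxyl cis to the C8 methyl as in the reduction of 5-substituted cyclohexenones.

Step 9
Reactants: 13 diol
Product: 14 bis(tert-butyldimethylsilyl) ether of 13
Conditions: TBSOTf, 2,6-lutidine, CH2Cl2, −78 → 0 °C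
Reagents that add atoms: tert-butyldimethylsilyl trifluoromethanesulfonate, CC(C)(C)[Si](C)(C)OS(=O)(=O)C(F)(F)F
Why: Exhaustive O-silylation of both allylic hydroxyls under non-ionising conditions; no stereocenter changes.

Step 10
Reactants: 14 bis(tert-butyldimethylsilyl) ether
Product: 15 6α-TBS ether with free C19 hydroxyl
Conditions: HF·pyridine, pyridine, THF, 0 °C
Reagents that add atoms: none
Why: Buffered fluoride cleaves the unhindered primary silyl ether much faster than the secondary one flanked by the ring substituents, which frees only the C19 hydroxyl for the tether.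

Step 11
Reactants: 15 6α-TBS ether with free C19 hydroxyl; 16 methyl pyruvate
Product: 18 triene, 15 joined through O19–Si(iPr)2–O to the enol of methyl pyruvate, via silyl triflate 17 (not isolated)
Conditions: iPr2Si(OTf)2, 2,6-lutidine, CH2Cl2, −78 °C; then 16, Et3N, −78 → 0 °C
Reagents that add atoms: diisopropylsilyl bis(trifluoromethanesulfonate), CC(C)[Si](OS(=O)(=O)C(F)(F)F)(OS(=O)(=O)C(F)(F)F)C(C)C
Why: Stepwise substitution at silicon, first by the primary alcohol and then by soft enolisation of the pyruvate ketone (it can enolise only toward its methyl group), should give the mixed silyl acetal/silyl enol ether that carries the captodative dienophile on the C19 oxygen.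

Step 12
Reactants: 18 triene
Product: 19 tricyclic Diels–Alder adduct (4R,5R,6S,8R,9S): C1=C10 alkene, 4α-O–Si(iPr)2–O–C19 bridge, 4β-CO2Me (C18), 6α-OTBS, 8α-Me, 9α-Me, 9β-CH2CH2OBn
Conditions: toluene (high dilution, degassed), BHT (cat.), 130 °C, sealed tube
Reagents that add atoms: none
Why: Thermal, concerted but asynchronous intramolecular [4+2] cycloaddition in which the 2-silyloxyacrylate (captodative dienophile, C3=C4) adds across the C2=C1–C10=C5 diene; the closest known reaction types are intramolecular Diels–Alder reactions through temporary silicon (silyl acetal) tethers and the intermolecular use of 2-oxyacrylates as dienophiles. Ring A closes in the [4+2] mode through the C2–C3 and C4–C5 bonds, and the six-membered 1,3-dioxa-2-silinane (C5–C19–O–Si–O–C4) closes around the same new C4–C5 bond. At C4 the short tether from the in-plane C19 can reach only the exo oxygen, so the oxygen ends cis to C19 (4α-O) and the ester endo and anti to C19 (C18 β). At C5 the dienophile must add to the β face of ring B: that face is open, whereas the α face carries the C6 silyloxy group next to C5 and the pseudoaxial C20 methyl, the ring B half-chair being held by the cis-diequatorial C6–O/C8–Me pair. The step also needs cycloaddition to outrun the 1,5-hydrogen shift open to a cis-substituted diene, for which it relies on intramolecular delivery of an activated dienophile; the regiochemistry is fixed by the tether and agrees with the polarisation of the two partners.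

Step 13
Reactants: 19 tricyclic Diels–Alder adduct
Product: 20 C18 primary alcohol
Conditions: DIBAL-H, CH2Cl2, −78 → 0 °C; aqueous potassium sodium tartrate work-up
Reagents that add atoms: none
Why: Hydride reduction of the methyl ester to the primary alcohol; silyl ethers, silylene, benzyl ether and the hindered alkene are inert, and the C4 stereocenter bears no acidic hydrogen.

Step 14
Reactants: 20 C18 primary alcohol
Product: 21 C18 tosylate
Conditions: TsCl, pyridine, DMAP (cat.), CH2Cl2, 0 °C → rt
Reagents that add atoms: p-toluenesulfonyl chloride, Cc1ccc(cc1)S(Cl)(=O)=O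
Why: O-sulfonylation of the only free hydroxyl; the neopentyl tosylate is inert to intermolecular substitution and is kept as the latent leaving group for epoxide closure once O4 is unmasked.

Step 15
Reactants: 21 C18 tosylate
Product: 23 1β-alcohol with 10β-H (trans-decalin), via alkylborane 22 (not isolated)
Conditions: BH3·THF, THF, 0 → 40 °C; then NaOH, H2O2, 0 °C
Reagents that add atoms: hydrogen peroxide, OO
Why: Brown hydroboration–oxidation: boron goes to the less substituted C1 and hydrogen to C10 in a syn addition from the β face, because the α face of the alkene is closed by the two axial carbons C19 (on C5) and C20 (on C9); oxidation with retention should give 1β-OH and 10β-H in one operation.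

Step 16
Reactants: 23 1β-alcohol; 24 (S)-2-methylbutanoic acid
Product: 25 1β-O-[(S)-2-methylbutanoyl] ester
Conditions: DCC, DMAP (cat.), CH2Cl2, 0 °C → rt
Reagents that add atoms: none
Why: Steglich esterification of the equatorial secondary alcohol, with catalytic DMAP at low temperature to keep the α-stereocenter of the acid intact.

Step 17
Reactants: 25 1β-ester
Product: 26 C12 primary alcohol
Conditions: H2 (1 atm), Pd/C, EtOAc, rt
Reagents that add atoms: none
Why: Hydrogenolysis of the benzyl ether; no alkene remains, and tosylate, silyl groups and ester are stable.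

Step 18
Reactants: 26 C12 primary alcohol
Product: 27 C12 aldehyde
Conditions: Dess–Martin periodinane, CH2Cl2, 0 °C → rt
Reagents that add atoms: none
Why: Dess–Martin oxidation of the only free alcohol to the aldehyde; the C1 oxygen is already acylated, so no lactol can form.

Step 19
Reactants: 27 C12 aldehyde; 28 3-bromofuran
Product: 30 3-furyl carbinol (C12 epimers), via 3-furyllithium 29 (not isolated)
Conditions: 28, n-BuLi, THF, −78 °C; then 27, −78 °C; H2O
Reagents that add atoms: none
Why: Bromine–lithium exchange at −78 °C (where the 3-lithiofuran does not isomerise) and 1,2-addition to the aldehyde, which is far faster than attack on the hindered C1 ester or the neopentyl tosylate; the C12 mixture is converged in steps 20 and 21.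

Step 20
Reactants: 30 3-furyl carbinol (C12 epimers)
Product: 31 3-furyl ketone
Conditions: Dess–Martin periodinane, CH2Cl2, 0 °C → rt
Reagents that add atoms: none
Why: Dess–Martin oxidation of the secondary heteroaryl carbinol removes the uncontrolled C12 center.

Step 21
Reactants: 31 3-furyl ketone
Product: 32 (12S)-3-furyl carbinol
Conditions: (R)-2-methyl-CBS-oxazaborolidine (cat.), BH3·SMe2, THF, −20 °C; MeOH quench
Reagents that add atoms: none
Why: Corey–Bakshi–Shibata reduction under reagent control: with the heteroaryl ring as the large group and the C11 methylene as the small one, the (R)-catalyst should deliver hydride to the face that gives the (S)-carbinol, as with aryl alkyl ketones.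

Step 22
Reactants: 32 (12S)-3-furyl carbinol; 24 (S)-2-methylbutanoic acid
Product: 33 1,12-bis[(S)-2-methylbutanoate]
Conditions: DCC, DMAP (cat.), CH2Cl2, 0 °C → rt
Reagents that add atoms: none
Why: Steglich esterification of the secondary carbinol with retention at C12.

Step 23
Reactants: 33 1,12-bis[(S)-2-methylbutanoate]
Product: 35 4α,18-epoxide with free 6α- and 19-hydroxyls, via triol tosylate 34 (not isolated)
Conditions: TBAF, THF, 0 °C → rt
Reagents that add atoms: none
Why: Fluoride removes the silylene and the C6 silyl ether, and the liberated C4 alkoxide displaces the adjacent primary tosylate (3-exo-tet Williamson closure) with retention at C4; C19–O cannot compete because C18 and C19 are trans-diaxial.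

Step 24
Reactants: 35 epoxy diol
Product: 36 6α,19-diacetate (epoxide, furan)
Conditions: Ac2O, pyridine, DMAP (cat.), CH2Cl2, rt
Reagents that add atoms: acetic anhydride, CC(=O)OC(C)=O
Why: Acetylation of the primary C19 and secondary C6 hydroxyls in one operation; no other hydroxyl is present.

Step 25
Reactants: 36 6α,19-diacetate
Product: 38 γ-hydroxybutenolide (hydroxyl on C16), via endoperoxide 37 (not isolated)
Conditions: O2, 5,10,15,20-tetraphenylporphyrin (cat.), visible light, iPr2NEt, CH2Cl2, −78 °C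
Reagents that add atoms: dioxygen, O=O
Why: Singlet-oxygen [4+2] cycloaddition to the furan and base-induced Kornblum–DeLaMare fragmentation, the hindered amine removing the less hindered bridgehead hydrogen (C15) so that the carbonyl forms at C15 and the side chain sits on the β-carbon.

Step 26
Reactants: 38 γ-hydroxybutenolide
Product: 40 butenolide with 4α,18-epoxide, via hydroxy carboxylate 39 (not isolated)
Conditions: NaBH4, EtOH, 0 °C; then AcOH
Reagents that add atoms: none
Why: Borohydride reduces the lactol (masked aldehyde) at C16 to the 4-hydroxybut-2-enoate whose hydroxymethyl group is cis to the carboxylate, which relactonises on mild acidification to the 4-substituted furan-2(5H)-one; acetates, esters and epoxide survive at 0 °C.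

Step 27
Reactants: 40 butenolide with 4α,18-epoxide
Product: 41 ajugaciliatin A
Conditions: pyridinium chloride, CH2Cl2, rt
Reagents that add atoms: pyridinium chloride, c1cc[nH+]cc1.[Cl-]
Why: Acid-assisted SN2 opening of the spiro-epoxide by chloride at the unhindered primary C18 leaves the C4–O bond, and so the 4α-hydroxyl configuration, untouched; attack at the tertiary C4 is blocked by the adjacent quaternary C5.

**Compound list**

1 | 2-(benzyloxy)ethanol | OCCOCc1ccccc1 | starting material
2 | 2-(benzyloxy)ethyl trifluoromethanesulfonate | O=S(=O)(OCCOCc1ccccc1)C(F)(F)F | intermediate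
3 | (R)-carvone, (5R)-2-methyl-5-(prop-1-en-2-yl)cyclohex-2-en-1-one | CC1=CC[C@@H](C(C)=C)CC1=O | starting material
4 | lithium (3R,5R)-2,3-dimethyl-5-(prop-1-en-2-yl)cyclohex-1-en-1-olate | [Li]OC1=C(C)[C@H](C)C[C@@H](C(C)=C)C1 | intermediate
5 | (2S,3R,5R)-2-[2-(benzyloxy)ethyl]-2,3-dimethyl-5-(prop-1-en-2-yl)cyclohexan-1-one | c1ccccc1COCC[C@@]2(C)[C@H](C)C[C@@H](C(C)=C)CC2=O | intermediate
6 | (2S,3R,5R)-2-[2-(benzyloxy)ethyl]-5-(1-hydroperoxy-1-methoxyethyl)-2,3-dimethylcyclohexan-1-one | c1ccccc1COCC[C@@]2(C)[C@H](C)C[C@@H](C(C)(OC)OO)CC2=O | intermediate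
7 | (5R,6S)-6-[2-(benzyloxy)ethyl]-5,6-dimethylcyclohex-2-en-1-one | c1ccccc1COCC[C@@]2(C)[C@H](C)CC=CC2=O | intermediate
8 | 2,3-epoxide of 7 on the β face (trans to the C8 methyl) | c1ccccc1COCC[C@@]2(C)[C@H](C)C[C@H]3O[C@H]3C2=O | intermediate
9 | (4S,5R)-4-[2-(benzyloxy)ethyl]-4,5-dimethylcyclohexane-1,3-dione | c1ccccc1COCC[C@@]2(C)[C@H](C)CC(=O)CC2=O | intermediate
10 | (6S,7R)-6-[2-(benzyloxy)ethyl]-6,7-dimethyl-7,8-dihydro-4H-1,3-benzodioxin-5(6H)-one | c1ccccc1COCC[C@@]2(C)[C@H](C)CC3=C(COCO3)C2=O | intermediate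
11 | (6S,7R)-6-[2-(benzyloxy)ethyl]-5-ethenyl-6,7-dimethyl-5,6,7,8-tetrahydro-4H-1,3-benzodioxin-5-ol (C10 epimers) | c1ccccc1COCC[C@@]2(C)[C@H](C)CC3=C(COCO3)C2(O)C=C | intermediate
12 | (4S,5R)-4-[2-(benzyloxy)ethyl]-3-ethenyl-2-(hydroxymethyl)-4,5-dimethylcyclohex-2-en-1-one | c1ccccc1COCC[C@@]2(C)[C@H](C)CC(=O)C(CO)=C2C=C | intermediate
13 | (1S,4S,5R)-4-[2-(benzyloxy)ethyl]-3-ethenyl-2-(hydroxymethyl)-4,5-dimethylcyclohex-2-en-1-ol | c1ccccc1COCC[C@@]2(C)[C@H](C)C[C@H](O)C(CO)=C2C=C | intermediate
14 | bis(tert-butyldimethylsilyl) ether of 13 (6α-OTBS, 19-OTBS) | c1ccccc1COCC[C@@]2(C)[C@H](C)C[C@H](O[Si](C)(C)C(C)(C)C)C(CO[Si](C)(C)C(C)(C)C)=C2C=C | intermediate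
15 | 6α-TBS ether of 13 with free C19 hydroxyl | c1ccccc1COCC[C@@]2(C)[C@H](C)C[C@H](O[Si](C)(C)C(C)(C)C)C(CO)=C2C=C | intermediate
16 | methyl pyruvate | CC(=O)C(=O)OC | starting material
17 | 15 silylated on O19 as the diisopropylsilyl triflate | c1ccccc1COCC[C@@]2(C)[C@H](C)C[C@H](O[Si](C)(C)C(C)(C)C)C(CO[Si](C(C)C)(C(C)C)OS(=O)(=O)C(F)(F)F)=C2C=C | intermediate
18 | triene: 15 joined through O19–Si(iPr)2–O to the enol of methyl pyruvate (methyl 2-silyloxyacrylate) | c1ccccc1COCC[C@@]2(C)[C@H](C)C[C@H](O[Si](C)(C)C(C)(C)C)C(CO[Si](C(C)C)(C(C)C)OC(=C)C(=O)OC)=C2C=C | intermediate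
19 | Diels–Alder adduct (4R,5R,6S,8R,9S): C1=C10 alkene, 4α-O–Si(iPr)2–O–C19 silylene, 4β-CO2Me, 6α-OTBS, 8α-Me, 9α-Me, 9β-CH2CH2OBn | c1ccccc1COCC[C@@]2(C)[C@H](C)C[C@H](O[Si](C)(C)C(C)(C)C)[C@]3(CO[Si](C(C)C)(C(C)C)O4)C2=CCC[C@]34C(=O)OC | intermediate
20 | 19 with the ester reduced to the C18 primary alcohol | c1ccccc1COCC[C@@]2(C)[C@H](C)C[C@H](O[Si](C)(C)C(C)(C)C)[C@]3(CO[Si](C(C)C)(C(C)C)O4)C2=CCC[C@]34CO | intermediate
21 | C18 p-toluenesulfonate of 20 | c1ccccc1COCC[C@@]2(C)[C@H](C)C[C@H](O[Si](C)(C)C(C)(C)C)[C@]3(CO[Si](C(C)C)(C(C)C)O4)C2=CCC[C@]34COS(=O)(=O)c5ccc(C)cc5 | intermediate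
22 | 1β-boryl, 10β-H alkylborane from 21 | c1ccccc1COCC[C@@]2(C)[C@H](C)C[C@H](O[Si](C)(C)C(C)(C)C)[C@]3(CO[Si](C(C)C)(C(C)C)O4)[C@@H]2[C@H](B)CC[C@]34COS(=O)(=O)c5ccc(C)cc5 | intermediate
23 | 1β-alcohol, 10β-H trans-decalin (1R,10R) | c1ccccc1COCC[C@@]2(C)[C@H](C)C[C@H](O[Si](C)(C)C(C)(C)C)[C@]3(CO[Si](C(C)C)(C(C)C)O4)[C@@H]2[C@H](O)CC[C@]34COS(=O)(=O)c5ccc(C)cc5 | intermediate
24 | (S)-2-methylbutanoic acid | CC[C@H](C)C(=O)O | starting material
25 | 1β-O-[(S)-2-methylbutanoyl] ester of 23 | c1ccccc1COCC[C@@]2(C)[C@H](C)C[C@H](O[Si](C)(C)C(C)(C)C)[C@]3(CO[Si](C(C)C)(C(C)C)O4)[C@@H]2[C@H](OC(=O)[C@@H](C)CC)CC[C@]34COS(=O)(=O)c5ccc(C)cc5 | intermediate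
26 | C12 primary alcohol (benzyl removed) | OCC[C@@]2(C)[C@H](C)C[C@H](O[Si](C)(C)C(C)(C)C)[C@]3(CO[Si](C(C)C)(C(C)C)O4)[C@@H]2[C@H](OC(=O)[C@@H](C)CC)CC[C@]34COS(=O)(=O)c5ccc(C)cc5 | intermediate
27 | C12 aldehyde | O=CC[C@@]2(C)[C@H](C)C[C@H](O[Si](C)(C)C(C)(C)C)[C@]3(CO[Si](C(C)C)(C(C)C)O4)[C@@H]2[C@H](OC(=O)[C@@H](C)CC)CC[C@]34COS(=O)(=O)c5ccc(C)cc5 | intermediate
28 | 3-bromofuran | Brc1ccoc1 | starting material
29 | 3-furyllithium | [Li]c1ccoc1 | intermediate
30 | 12-(3-furyl) carbinol, C12 epimers | OC(C[C@@]2(C)[C@H](C)C[C@H](O[Si](C)(C)C(C)(C)C)[C@]3(CO[Si](C(C)C)(C(C)C)O4)[C@@H]2[C@H](OC(=O)[C@@H](C)CC)CC[C@]34COS(=O)(=O)c5ccc(C)cc5)c1ccoc1 | intermediate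
31 | 12-oxo 3-furyl ketone | O=C(C[C@@]2(C)[C@H](C)C[C@H](O[Si](C)(C)C(C)(C)C)[C@]3(CO[Si](C(C)C)(C(C)C)O4)[C@@H]2[C@H](OC(=O)[C@@H](C)CC)CC[C@]34COS(=O)(=O)c5ccc(C)cc5)c1ccoc1 | intermediate
32 | (12S)-12-(3-furyl) carbinol | O[C@@H](C[C@@]2(C)[C@H](C)C[C@H](O[Si](C)(C)C(C)(C)C)[C@]3(CO[Si](C(C)C)(C(C)C)O4)[C@@H]2[C@H](OC(=O)[C@@H](C)CC)CC[C@]34COS(=O)(=O)c5ccc(C)cc5)c1ccoc1 | intermediate
33 | 1β,12S-bis[(S)-2-methylbutanoate] (silylene, 6α-OTBS, 18-OTs, furan) | CC[C@H](C)C(=O)O[C@@H](C[C@@]2(C)[C@H](C)C[C@H](O[Si](C)(C)C(C)(C)C)[C@]3(CO[Si](C(C)C)(C(C)C)O4)[C@@H]2[C@H](OC(=O)[C@@H](C)CC)CC[C@]34COS(=O)(=O)c5ccc(C)cc5)c1ccoc1 | intermediate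
34 | 4α,6α,19-triol 18-tosylate | CC[C@H](C)C(=O)O[C@@H](C[C@@]2(C)[C@H](C)C[C@H](O)[C@]3(CO)[C@@H]2[C@H](OC(=O)[C@@H](C)CC)CC[C@]3(O)COS(=O)(=O)c5ccc(C)cc5)c1ccoc1 | intermediate
35 | 4α,18-epoxide with 6α- and 19-hydroxyls | CC[C@H](C)C(=O)O[C@@H](C[C@@]2(C)[C@H](C)C[C@H](O)[C@]3(CO)[C@@H]2[C@H](OC(=O)[C@@H](C)CC)CC[C@]34CO4)c1ccoc1 | intermediate
36 | 6α,19-diacetate of 35 | CC[C@H](C)C(=O)O[C@@H](C[C@@]2(C)[C@H](C)C[C@H](OC(C)=O)[C@]3(COC(C)=O)[C@@H]2[C@H](OC(=O)[C@@H](C)CC)CC[C@]34CO4)c1ccoc1 | intermediate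
37 | furan 2,5-endoperoxide of 36 | CC[C@H](C)C(=O)O[C@@H](C[C@@]2(C)[C@H](C)C[C@H](OC(C)=O)[C@]3(COC(C)=O)[C@@H]2[C@H](OC(=O)[C@@H](C)CC)CC[C@]34CO4)C1=CC5OOC1O5 | intermediate
38 | 16-hydroxybutenolide (5-hydroxy-4-substituted furan-2(5H)-one, C16 epimers) | CC[C@H](C)C(=O)O[C@@H](C[C@@]2(C)[C@H](C)C[C@H](OC(C)=O)[C@]3(COC(C)=O)[C@@H]2[C@H](OC(=O)[C@@H](C)CC)CC[C@]34CO4)C1=CC(=O)OC1O | intermediate
39 | sodium 4-hydroxy-3-substituted but-2-enoate, hydroxymethyl cis to the carboxylate (ring-opened lactone) | CC[C@H](C)C(=O)O[C@@H](C[C@@]2(C)[C@H](C)C[C@H](OC(C)=O)[C@]3(COC(C)=O)[C@@H]2[C@H](OC(=O)[C@@H](C)CC)CC[C@]34CO4)/C(CO)=C/C(=O)[O-].[Na+] | intermediate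
40 | butenolide with 4α,18-epoxide | CC[C@H](C)C(=O)O[C@@H](C[C@@]2(C)[C@H](C)C[C@H](OC(C)=O)[C@]3(COC(C)=O)[C@@H]2[C@H](OC(=O)[C@@H](C)CC)CC[C@]34CO4)C1=CC(=O)OC1 | intermediate
41 | ajugaciliatin A | CC[C@H](C)C(=O)O[C@@H](C[C@@]1(C)[C@H](C)C[C@H](OC(C)=O)[C@]2(COC(C)=O)[C@@H]1[C@H](OC(=O)[C@@H](C)CC)CC[C@]2(O)CCl)C1=CC(=O)OC1 | target

**Step count and risks**

Total step count: 27. Longest linear sequence: 27 steps (steps 1–27, from 2-(benzyloxy)ethanol 1 through triflate 2; (R)-carvone 3 enters at step 2).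

Three steps most likely to fail:

Step 12. What may go wrong: the twisted diene with its fully substituted terminus reacts too slowly, so that a 1,5-hydrogen shift in the diene or loss of the silyl enol ether competes, or the dienophile adds to both faces of ring B. The fallback sets out from 12 and comes back at 21. The C19 hydroxyl of dienone 12 is tethered as in step 11 (iPr2Si(OTf)2, 2,6-lutidine; then methyl pyruvate, Et3N) to give the dienone silyl enol ether F1. Me2AlCl in CH2Cl2 at −78 °C then promotes a stepwise, polarity-matched annulation: vinylogous Mukaiyama–Michael addition of C3 to the δ-carbon C2 of the activated dienone, then aldol addition of the dienolate carbon C5 to the silyl-activated pyruvate carbonyl C4 inside the tether. This forms the same two bonds without heat and gives the tricyclic keto ester F2. DIBAL-H reduces ketone and ester to the 6α,18-diol F3 (axial hydride delivery from the β face), TsCl/pyridine sulfonylates only the primary C18 hydroxyl to give the hydroxy tosylate F4, and TBSOTf/2,6-lutidine gives 21.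

Step 15. What may go wrong: borane adds too slowly to the trisubstituted alkene between two quaternary carbons, or forcing conditions erode face selectivity and attack the silyl groups. The fallback sets out from 21 and comes back at 23. Dimethyldioxirane in acetone epoxidises the alkene from the open β face to the 1β,10β-epoxide F5. Cp2TiCl (from Cp2TiCl2 and Zn) with 1,4-cyclohexadiene in THF then opens it by electron transfer from trivalent titanium at the tertiary C10–O bond, and hydrogen-atom transfer to the C10 radical from the β face gives 23 (anti-Markovnikov reductive epoxide opening).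

Step 6. What may go wrong: acetalisation onto the wrong carbonyl, or condensation of the dione with formaldehyde to a methylene-bridged dimer. The fallback sets out from 9 and comes back at 12. Isobutanol and TsOH in benzene (Dean–Stark) give, under equilibrating conditions that keep the neopentyl C10 carbonyl, the isobutyl vinylogous ester F6 (a regioisomer is separable). N-Iodosuccinimide iodinates C5 to the iodo vinylogous ester F7. Stille coupling with (tributylstannyl)methanol and Pd(PPh3)4 installs C19 as the hydroxymethyl vinylogous ester F8. Excess vinylmagnesium bromide/CeCl3 gives the tertiary alcohol F9, which aqueous HCl converts into 12 with loss of isobutanol.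

Further compounds
F1 | step 12 | dienone 12 joined through O19–Si(iPr)2–O to the enol of methyl pyruvate | c1ccccc1COCC[C@@]2(C)[C@H](C)CC(=O)C(CO[Si](C(C)C)(C(C)C)OC(=C)C(=O)OC)=C2C=C
F2 | step 12 | tricyclic keto ester: 6-oxo analogue of 19 (C1=C10, 4α-O/19-O silylene, 4β-CO2Me) | c1ccccc1COCC[C@@]2(C)[C@H](C)CC(=O)[C@]3(CO[Si](C(C)C)(C(C)C)O4)C2=CCC[C@]34C(=O)OC
F3 | step 12 | 6α,18-diol with silylene and C1=C10 alkene | c1ccccc1COCC[C@@]2(C)[C@H](C)C[C@H](O)[C@]3(CO[Si](C(C)C)(C(C)C)O4)C2=CCC[C@]34CO
F4 | step 12 | 6α-hydroxy 18-tosylate with silylene and C1=C10 alkene | c1ccccc1COCC[C@@]2(C)[C@H](C)C[C@H](O)[C@]3(CO[Si](C(C)C)(C(C)C)O4)C2=CCC[C@]34COS(=O)(=O)c5ccc(C)cc5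
F5 | step 15 | 1β,10β-epoxide of 21 | c1ccccc1COCC[C@@]2(C)[C@H](C)C[C@H](O[Si](C)(C)C(C)(C)C)[C@]3(CO[Si](C(C)C)(C(C)C)O4)[C@@]25O[C@@H]5CC[C@]34COS(=O)(=O)c6ccc(C)cc6
F6 | step 6 | (5R,6S)-6-[2-(benzyloxy)ethyl]-5,6-dimethyl-3-(2-methylpropoxy)cyclohex-2-en-1-one | c1ccccc1COCC[C@@]2(C)[C@H](C)CC(OCC(C)C)=CC2=O
F7 | step 6 | (5R,6S)-6-[2-(benzyloxy)ethyl]-2-iodo-5,6-dimethyl-3-(2-methylpropoxy)cyclohex-2-en-1-one | c1ccccc1COCC[C@@]2(C)[C@H](C)CC(OCC(C)C)=C(I)C2=O
F8 | step 6 | (5R,6S)-6-[2-(benzyloxy)ethyl]-2-(hydroxymethyl)-5,6-dimethyl-3-(2-methylpropoxy)cyclohex-2-en-1-one | c1ccccc1COCC[C@@]2(C)[C@H](C)CC(OCC(C)C)=C(CO)C2=O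
F9 | step 6 | (5R,6S)-6-[2-(benzyloxy)ethyl]-1-ethenyl-2-(hydroxymethyl)-5,6-dimethyl-3-(2-methylpropoxy)cyclohex-2-en-1-ol (C10 epimers) | c1ccccc1COCC[C@@]2(C)[C@H](C)CC(OCC(C)C)=C(CO)C2(O)C=C
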